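**Plan**

- Ring numbering used throughout: C1 (CH bearing the first coumarin), C2=C3 (methyl on C3), C4H2, C5Me2, C6H, carbinol carbon C7. The C7 oxygen can reach C3 across the ring, so a C7–O unit bridges C6 and C3, the two ends of a C6=C1–C2=C3 diene; a 2-oxabicyclo[2.2.2]oct-5-ene is latent in the target.
- Retrosynthesis: the C7 carbinol goes back to its ketone and from there to the C7 epimer. The C1–aryl bond is then cut as a Friedel–Crafts bond between citropten and the allyl cation C1–C2–C3 released from the bridged tertiary allylic ether. Last, C6–C7 and C3–O are cut together as an oxa-Diels–Alder reaction of the coumarin-8-carbaldehyde with 1,5,5-trimethylcyclohexa-1,3-diene.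
- Forward: the diene comes from isophorone (tosylhydrazone, Shapiro) and the aldehyde from citropten (Vilsmeier–Haack). The cycloaddition closes the only new ring. Acid then opens the ether and joins the second coumarin to C1, and oxidation followed by reduction inverts C7.
- Stereochemistry: C6 comes from the chiral Brønsted acid in the cycloaddition. C1 comes from arene attack anti to the C6 substituent (trans). C7 comes from Felkin–Anh hydride addition to the aryl ketone.

Key step: step 4

Assumption: the aryl group is taken to enter endo in the cycloaddition, and the catalyst enantiomer that gives the (4R) series has to be identified in a first run, since the sense of induction cannot be assigned by analogy for this diene.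

**Step 1**
Reactants: 1 isophorone
Product: 2 N'-(3,5,5-trimethylcyclohex-2-en-1-ylidene)-4-methylbenzenesulfonohydrazide (isophorone tosylhydrazone; E/Z mixture at C=N)
Conditions: TsNHNH2, cat. HCl, EtOH, reflux
Reagents that add atoms: p-toluenesulfonyl hydrazide, Cc1ccc(cc1)S(=O)(=O)NN
Why: Acid-catalysed condensation of a ketone with a sulfonyl hydrazide (tosylhydrazone formation) is reliable for enones and creates no stereocentre.

**Step 2**
Reactants: 2 isophorone tosylhydrazone
Product: 4 1,5,5-trimethylcyclohexa-1,3-diene, via vinyllithium 3 (not isolated)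
Conditions: MeLi (2.2 equiv), Et2O, 0 °C → rt; then H2O; distillation
Reagents that add atoms: none
Why: In this Shapiro reaction the base removes N–H and then a proton of the only sp3 α-carbon (the CH2 next to CMe2), loss of sulfinate and N2 gives the vinyllithium, and its protonation leaves the conjugated diene with the new double bond toward the gem-dimethyl carbon and no stereocentre.

**Step 3**
Reactants: 5 citropten
Product: 7 5,7-dimethoxy-2-oxo-2H-chromene-8-carbaldehyde, via iminium chloride 6 (not isolated)
Conditions: POCl3, DMF, 0 → 70 °C; then aq. NaOAc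
Reagents that add atoms: N,N-dimethylformamide, CN(C)C=O (formyl carbon); water, O (carbonyl oxygen)
Why: Vilsmeier–Haack formylation should attack C8, the most nucleophilic and less hindered free position of a 5,7-dioxygenated coumarin (ortho to the 7-methoxy group and the ring oxygen, para to the 5-methoxy group), as acylations of related coumarins do, and it forms no stereocentre.

**Step 4**
Reactants: 4 the trimethylcyclohexadiene; 7 the citropten-derived carbaldehyde
Product: 8 (1R,3S,4R)-3-(5,7-dimethoxy-2-oxo-2H-chromen-8-yl)-1,8,8-trimethyl-2-oxabicyclo[2.2.2]oct-5-ene (aryl endo, syn to the C5=C6 bridge)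
Conditions: chiral imidodiphosphorimidate (IDPi) Brønsted acid (5 mol %) of the sense that gives the (4R) series, diene in threefold excess, 5 Å MS, CHCl3, −20 °C → rt
Reagents that add atoms: none
Why: The confined chiral acid activates the formyl oxygen inside its ion-pair pocket, the aldehyde carbon attacks the unsubstituted diene terminus next to CMe2 while positive charge builds at the methyl-bearing terminus, and the oxygen collapses onto that terminus in the same asynchronous [4+2] event. The closest known reaction type is the Brønsted-acid-catalysed oxa-Diels–Alder reaction of unactivated aldehydes with simple dienes, including its enantioselective version with confined imidodiphosphorimidates and the acid-promoted additions to cyclohexa-1,3-dienes that give 2-oxabicyclo[2.2.2]octenes. The one new ring, the dihydropyran O2–C3–C4–C5=C6–C1, closes by suprafacial [4+2] cycloaddition across the s-cis-locked cyclic diene (in the stepwise limit, six-membered collapse of the oxygen onto the allyl cation). C4 is set by the catalyst, which selects the diene face; C1 follows from C4 because both bonds form on the same face of the ring; C3 follows from the endo position of the aryl group, which the syn methyl of the neighbouring gem-dimethyl carbon enforces by blocking the exo position. The step needs regioselectivity, secured by the ring methyl group that makes its terminus the cation-stabilising site, and enantioface selection, which only the catalyst supplies; the endo/exo outcome is not critical because C3 later passes through the ketone.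

**Step 5**
Reactants: 8 the oxabicycle; 5 citropten
Product: 9 8-[(1S,6R)-6-[(S)-(5,7-dimethoxy-2-oxo-2H-chromen-8-yl)(hydroxy)methyl]-3,5,5-trimethylcyclohex-2-en-1-yl]-5,7-dimethoxy-2H-chromen-2-one (C7 epimer of the target)
Conditions: BF3·OEt2 (0.3 equiv), citropten in threefold excess, CH2Cl2, −40 → 0 °C; aq. NaHCO3
Reagents that add atoms: none
Why: In this SN1-type Friedel–Crafts allylation the Lewis acid ionises the tertiary allylic bridgehead C–O bond, and C8 of citropten attacks the secondary terminus of the 3-methylcyclohexenyl cation on the face opposite the neighbouring carbinol-bearing substituent, which sets C1 trans (S), as in the acid-mediated coupling of terpenoid tertiary allylic alcohols with resorcinols.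

**Step 6**
Reactants: 9 the (S)-carbinol
Product: 10 8-[(1S,6R)-6-(5,7-dimethoxy-2-oxo-2H-chromene-8-carbonyl)-3,5,5-trimethylcyclohex-2-en-1-yl]-5,7-dimethoxy-2H-chromen-2-one
Conditions: Dess–Martin periodinane, NaHCO3, CH2Cl2, 0 °C → rt
Reagents that add atoms: none
Why: Buffered Dess–Martin oxidation should convert the hindered secondary benzylic alcohol into the aryl ketone without touching the alkene or the lactones, and C6 already has the more stable trans arrangement, so any enolisation should return the same epimer.

**Step 7**
Reactants: 10 the aryl ketone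
Product: 11 8-[(1S,6R)-6-[(R)-(5,7-dimethoxy-2-oxo-2H-chromen-8-yl)(hydroxy)methyl]-3,5,5-trimethylcyclohex-2-en-1-yl]-5,7-dimethoxy-2H-chromen-2-one (IN0553)
Conditions: NaBH4, CeCl3·7H2O, MeOH/THF, −40 → 0 °C
Reagents that add atoms: none
Why: Luche reduction, which spares coumarin lactones, should follow the Felkin–Anh model with the bond to the quaternary C5 antiperiplanar to the incoming hydride and the hydride passing the small C6–H, which means attack on the Si face of the ketone and the (R)-carbinol.

**Compound list**

1 | isophorone (3,5,5-trimethylcyclohex-2-en-1-one) | CC1=CC(=O)CC(C)(C)C1 | starting material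
2 | isophorone tosylhydrazone (E/Z mixture at C=N) | CC1=CC(=NNS(=O)(=O)c2ccc(C)cc2)CC(C)(C)C1 | intermediate
3 | 3-lithio-1,5,5-trimethylcyclohexa-1,3-diene (vinyllithium) | [Li]C1=CC(C)(C)CC(C)=C1 | intermediate
4 | 1,5,5-trimethylcyclohexa-1,3-diene | CC1=CC=CC(C)(C)C1 | intermediate
5 | citropten (5,7-dimethoxy-2H-chromen-2-one) | COc1cc(OC)c2ccc(=O)oc2c1 | starting material
6 | N-[(5,7-dimethoxy-2-oxo-2H-chromen-8-yl)methylidene]-N-methylmethanaminium chloride | COc1cc(OC)c2ccc(=O)oc2c1C=[N+](C)C.[Cl-] | intermediate
7 | 5,7-dimethoxy-2-oxo-2H-chromene-8-carbaldehyde | COc1cc(OC)c2ccc(=O)oc2c1C=O | intermediate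
8 | (1R,3S,4R)-3-(5,7-dimethoxy-2-oxo-2H-chromen-8-yl)-1,8,8-trimethyl-2-oxabicyclo[2.2.2]oct-5-ene | C[C@@]12CC(C)(C)[C@@H](C=C1)[C@@H](c1c(OC)cc(OC)c3ccc(=O)oc13)O2 | intermediate
9 | 8-[(1S,6R)-6-[(S)-(5,7-dimethoxy-2-oxo-2H-chromen-8-yl)(hydroxy)methyl]-3,5,5-trimethylcyclohex-2-en-1-yl]-5,7-dimethoxy-2H-chromen-2-one | COc1cc(OC)c2ccc(=O)oc2c1[C@H]1C=C(C)CC(C)(C)[C@@H]1[C@H](O)c1c(OC)cc(OC)c2ccc(=O)oc12 | intermediate
10 | 8-[(1S,6R)-6-(5,7-dimethoxy-2-oxo-2H-chromene-8-carbonyl)-3,5,5-trimethylcyclohex-2-en-1-yl]-5,7-dimethoxy-2H-chromen-2-one | COc1cc(OC)c2ccc(=O)oc2c1[C@H]1C=C(C)CC(C)(C)[C@@H]1C(=O)c1c(OC)cc(OC)c2ccc(=O)oc12 | intermediate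
11 | 8-[(1S,6R)-6-[(R)-(5,7-dimethoxy-2-oxo-2H-chromen-8-yl)(hydroxy)methyl]-3,5,5-trimethylcyclohex-2-en-1-yl]-5,7-dimethoxy-2H-chromen-2-one (IN0553) | COc1cc(OC)c2ccc(=O)oc2c1[C@H]1C=C(C)CC(C)(C)[C@@H]1[C@@H](O)c1c(OC)cc(OC)c2ccc(=O)oc12 | target

**Step count**

Total steps: 7. Longest linear sequence: 6 (1 → 2 → 4 → 8 → 9 → 10 → 11; the branch from citropten is 5 steps).

**Steps most likely to fail**

Step 4. The hindered, electron-rich formyl group may be activated too weakly inside the confined acid, whose proton is also bound by the coumarin carbonyls, so that turnover stalls or the two diene faces are not told apart. Fallback: from 4 and 7 the cycloaddition is run with a small achiral acid (catalytic TfOH or BF3·OEt2, CH2Cl2, −78 → −20 °C), the established racemic acid-promoted oxa-Diels–Alder reaction. This gives 8 together with its mirror image, (1S,3R,4S)-3-(5,7-dimethoxy-2-oxo-2H-chromen-8-yl)-1,8,8-trimethyl-2-oxabicyclo[2.2.2]oct-5-ene F1. Preparative chromatography on a chiral stationary phase delivers enantiopure 8, where the route resumes.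

Step 5. Capture of the allyl cation by the only moderately nucleophilic coumarin may be outpaced by proton loss or re-closure. Under longer acid exposure the liberated electron-rich benzylic C7–OH may ionise or add back to the C2=C3 double bond. Attack through C6 of citropten is a further possible leak. Fallback: from 8 the cation is intercepted by the far more nucleophilic 3,5-dimethoxyphenol (cat. BF3·OEt2, CH2Cl2, −40 °C), as in terpenylations of resorcinol ethers. This gives 2-[(1S,6R)-6-[(S)-(5,7-dimethoxy-2-oxo-2H-chromen-8-yl)(hydroxy)methyl]-3,5,5-trimethylcyclohex-2-en-1-yl]-3,5-dimethoxyphenol F2 with the same trans sense. Magnesium-mediated ortho-formylation (MgCl2, Et3N, paraformaldehyde, MeCN) can enter only the single free position ortho to the phenol and gives 2-hydroxy-4,6-dimethoxy-3-[(1S,6R)-6-[(S)-(5,7-dimethoxy-2-oxo-2H-chromen-8-yl)(hydroxy)methyl]-3,5,5-trimethylcyclohex-2-en-1-yl]benzaldehyde F3. Wittig olefination with Ph3P=CHCO2Et in hot N,N-diethylaniline, the standard coumarin synthesis from salicylaldehydes, passes through ethyl (Z)-3-{2-hydroxy-4,6-dimethoxy-3-[(1S,6R)-6-[(S)-(5,7-dimethoxy-2-oxo-2H-chromen-8-yl)(hydroxy)methyl]-3,5,5-trimethylcyclohex-2-en-1-yl]phenyl}prop-2-enoate F4, which lactonises to 9, where the route resumes.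

Step 7. With two bulky α-branches (the quaternary C5 and the aryl-bearing C1) the facial preference of the ketone is not clear-cut, so hydride may enter from the Re face and return the (S)-carbinol 9. Fallback: from 10 substrate control is replaced by reagent control, a Corey–Bakshi–Shibata reduction (Me-oxazaborolidine, catecholborane, toluene, −40 °C). The catalyst enantiomer is the one that delivers hydride to the Si face. This leads directly to 11 and makes no new compound (F0); any 9 formed is returned to step 6.

**Further compounds**

F1 | step 4 | (1S,3R,4S)-3-(5,7-dimethoxy-2-oxo-2H-chromen-8-yl)-1,8,8-trimethyl-2-oxabicyclo[2.2.2]oct-5-ene (enantiomer of 8) | C[C@]12CC(C)(C)[C@H](C=C1)[C@H](c1c(OC)cc(OC)c3ccc(=O)oc13)O2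
F2 | step 5 | 2-[(1S,6R)-6-[(S)-(5,7-dimethoxy-2-oxo-2H-chromen-8-yl)(hydroxy)methyl]-3,5,5-trimethylcyclohex-2-en-1-yl]-3,5-dimethoxyphenol | COc1cc(OC)c([C@H]2C=C(C)CC(C)(C)[C@@H]2[C@H](O)c2c(OC)cc(OC)c3ccc(=O)oc23)c(O)c1
F3 | step 5 | 2-hydroxy-4,6-dimethoxy-3-[(1S,6R)-6-[(S)-(5,7-dimethoxy-2-oxo-2H-chromen-8-yl)(hydroxy)methyl]-3,5,5-trimethylcyclohex-2-en-1-yl]benzaldehyde | COc1cc(OC)c([C@H]2C=C(C)CC(C)(C)[C@@H]2[C@H](O)c2c(OC)cc(OC)c3ccc(=O)oc23)c(O)c1C=O
F4 | step 5 | ethyl (Z)-3-{2-hydroxy-4,6-dimethoxy-3-[(1S,6R)-6-[(S)-(5,7-dimethoxy-2-oxo-2H-chromen-8-yl)(hydroxy)methyl]-3,5,5-trimethylcyclohex-2-en-1-yl]phenyl}prop-2-enoate | COc1cc(OC)c([C@H]2C=C(C)CC(C)(C)[C@@H]2[C@H](O)c2c(OC)cc(OC)c3ccc(=O)oc23)c(O)c1/C=C\C(=O)OCC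
F0 | step 7 | none | none
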